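(The numbers were drawn at random within sensible limits; the result is computed.)

The easy step first: precatalyst turns into catalyst on a clock of its own, whatever the substrate is doing.

    substrate + catalyst → catalyst + target (k1 = 1.8 M⁻¹ min⁻¹, Ea1 = 72.0 kJ mol⁻¹)
    substrate → side product (k2 = 4.5 × 10⁻⁴ min⁻¹, Ea2 = 108 kJ mol⁻¹)
    precatalyst → catalyst (k3 = 9.5 × 10⁻⁴ min⁻¹, Ea3 = 105 kJ mol⁻¹)
    (constants at 70 °C)
in all of them: substrate 0.012 M; precatalyst 5 mol%; time 8.0 h
- theta: temperature 110 °C
- eta: temperature 130 °C
- gamma: temperature 90 °C
- alpha: temperature 70 °C
- at 70 °C the constants are as listed, elsewhere as the activation energies make them
- the best flask by amount of target, in percent of the substrate charged; "all alike" if 1.5 percentage points covers them all (theta / eta / gamma / alpha / all alike)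
- amount of target at the end, in percent of the substrate charged, theta
- amount of target at the end, in percent of the substrate charged, eta
- amount of target at the end, in percent of the substrate charged, gamma
- amount of target at the end, in percent of the substrate charged, alpha

Write c for the share of the catalyst charge released so far. Both losses of substrate are first order in substrate, the catalytic one pseudo-first-order at a given c, so the substrate fraction cancels when you divide one rate by the other: target forms against side product as S·c. In alpha S is 2.40: this is the selectivity factor S, the catalytic rate with the whole charge released over the side rate. The side step has the larger activation energy, so with heat S goes to 1.20 in gamma, 0.643 in theta and 0.367 in eta.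

But c climbs from zero. Averaged over one lifetime of the side step, c is 0.584 at the constants of alpha, and I keep that figure for gamma, theta and eta: from coldest to hottest flask the release speeds up 240-fold and the side step 280-fold. A flask that uses up its substrate should then end at Sm/(1+Sm): 17.6% in eta, 27.3% in theta, 41.1% in gamma.

One number is not enough, though: the clock counts too. Gamma has 1.74 side lifetimes, so I expect it a little under its figure. Alpha has 0.216, with mean c 0.197 over the run. Its catalytic exposure is therefore 0.102, and its share of the conversion gives 8.75%. I put gamma first.

The forecast also named gamma, with 26.8% for theta, 17.7% for eta, 36.5% for gamma, below my figure, and 8.4% for alpha, reasoning that “heating favours substrate loss”.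

The simulation gives gamma, with 26.6% in theta, 17.7% in eta, 36.4% in gamma and 8.45% in alpha.

In alpha, release and side step ran together, half of their turnover up to the asked time done by 3.55 h and 3.69 h, and after 8.00 h substrate stood at 72.8% with precatalyst at 63.4%. With catalyst at 36.6%, S·c in alpha was 0.878 at that time, and the side step was using substrate 1.1 times as fast as the catalytic step.

Take the neighbour like alpha with 2 mol% of precatalyst: S falls to 0.960, and the same reckoning gives 3.60%. The simulation gives 3.48%.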